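The ratio I started from was reagent charged to substrate charged, since each target costs two reagents.

| setting | oak | maple | larch | alder | ash |
|---|---|---|---|---|---|
| substrate | 0.095 M | 0.095 M | 0.095 M | 0.095 M | 0.095 M |
| reagent | 0.0120 M | 0.0400 M | 0.100 M | 0.300 M | 1.00 M |
| time | 1.5 min | 1.5 min | 1.5 min | 1.5 min | 1.5 min |

    reagent + intermediate B → target (k1 = 0.477 /M/s)
    substrate → intermediate A (k2 = 0.0419 /s)
    reagent + intermediate A ⇌ intermediate C (K3 = 11 /M, k3 = 0.114 /M/s)
    reagent + target → over-reaction product (k4 = 0.0206 /M/s)
    reagent + intermediate A → intermediate B (k5 = 1.76 /M/s)

* amount of target at the end, in percent of the substrate charged for oak, maple, larch, alder, ash, in this order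
* the shape of the row from first to last (rises, then falls / hardly changes / falls all the way / falls, then rises / rises all the way)

- "hardly changes" means that all values lie within two and a half points (for a concentration: within two and a half percent of the largest)
- run time (oak): 1.5 min

I wrote R for the reagent charge and S for the substrate charge. Carrying S through both reagent steps takes 0.190 M, so I solved each side of that point and joined them.

In oak, reagent was the limiting reagent. The steps to intermediate B and to target competed for it, and the reagent concentration cancels from the ratio of their rates. I defined σ as the constant of the step to target over that of the step to intermediate B, a selectivity factor, 0.271. With [A] and [B] for the concentrations of intermediates A and B, target per intermediate B made was then σ[B]/[A], which sums to σ times R squared over 2[A] for [A] held steady. But [A] grew while reagent went. With S as intermediate A, reagent would decay at 0.167 /s, faster than the substrate's 0.0419 /s. So I took [A] as half of S, a round estimate. This gave oak 0.432%, and I carried that low-charge yield, σ times the square of R over S.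

In ash, I reckoned reagent as the charge less twice S, 0.810 M. At that level the steps to intermediate B and to target came out faster than the substrate's step, 0.386 /s at the slower of the two. So I put the arrival of target about 0.398 min into the run, and its later removal by the over-reaction at 0.0167 /s. That estimate gave ash 33.2%. I expected a rise, a turn above 0.190 M, and a fall.

The forecast read 0.35%, 5.5%, 29%, 76%, 32%, rises, then falls, and said “the row peaks near 0.3 M”.

The flask gave 0.390%, 4.50%, 27.5%, 75.2%, 34.1%, rises, then falls, turning at 0.27 M.

My yield for oak stood at 0.432% beside 0.390%, and oak's reagent ended at 0.210% of its charge. For maple the yield gave 4.80% beside 4.50%, and maple's reagent ended at 0.287% of its charge. In oak at 0.267 min, intermediate A was made 4.61 times faster than it was used up, each step taken net. Half of oak's turnover to intermediate B up to the end of the run was done by 0.266 min, when 48.8% of the substrate had reacted.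

The numbers come from no measurement, and the outcome is calculated.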